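**Plan**

1. Retrosynthesis: (a) the diol and the CH2OH group are traced to acetonide acid 13 (CH2OH from CO2H, diol from the isopropylidene acetal). (b) The carbocycle is opened at the bond between the quaternary carbinol carbon and the neighbouring CH(OBz), while the remote alkene carbon is re-joined to a carboxyl oxygen (retro Ireland–Claisen), giving δ-lactone 10 with an (E)-2-(benzoyloxy)vinyl group at C5. (c) The side chain C6=C7 and the lactone are traced to D-glucal.
2. Enabling feature: in the six-membered ring the quaternary C(OH)(CH2OH) is joined through the CH(OBz) carbon to the ring C=C. With CH2OH raised to CO2H the ring holds the unit O=C–C(q)–CH(OBz)–CH=CH, a γ,δ-unsaturated acid, which is the retron of an ester-enolate Claisen; the ring alkene carbon remote from C(q) is the former lactone C–O carbon.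
3. Forward order: D-glucal → 2,3-unsaturated δ-lactone → D-manno diol acetonide (temporary rings) → C6 aldehyde → (E)-alkenylboronate → (E)-enol benzoate → Claisen ring contraction, which closes the only carbocycle → CO2H to CH2OH → acetal hydrolysis.
4. Stereochemistry: C4 (kept as a benzoate carbon) and C5 (spent in the chirality transfer) come from D-glucal. C2–O and C3–O come from osmylation anti to the C4 benzoate. The quaternary carbon and the second benzoate carbon are both set in the key step, the first by C5 through a suprafacial boat, the second by the E geometry of the enol benzoate.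

Key step: step 9

Remark: compounds 1–11 carry carbohydrate locants (C1 = anomeric or lactone carbon). After the ring contraction old C2, C7, C6, C5, C4, C3 are positions 3a, 4, 5, 6, 7, 7a of the benzodioxole names, and old C1 is the exocyclic carbon.

**Route**

Step 1
Reactants: 1 D-glucal
Product: 3 3,4-di-O-benzoyl-6-O-(tert-butyldiphenylsilyl)-D-glucal, via 6-O-(tert-butyldiphenylsilyl)-D-glucal 2 (not isolated)
Conditions: TBDPSCl (1.05 equiv), pyridine, 0 °C; then BzCl (2.5 equiv), DMAP (cat.), 0 °C to rt
Reagents that add atoms: tert-butyl(chloro)diphenylsilane CC(C)(C)[Si](Cl)(c1ccccc1)c1ccccc1; benzoyl chloride O=C(Cl)c1ccccc1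
Why: The bulky silyl chloride should silylate only the primary C6 hydroxyl, and benzoyl chloride then acylates the two secondary hydroxyls in the same flask (selective silylation followed by pyridine-mediated esterification), with no stereocentre touched.

Step 2
Reactants: 3 3,4-di-O-benzoyl-6-O-(tert-butyldiphenylsilyl)-D-glucal
Product: 4 4-O-benzoyl-6-O-(tert-butyldiphenylsilyl)-2,3-dideoxy-D-erythro-hex-2-enono-1,5-lactone
Conditions: mCPBA (1.2 equiv), BF3·OEt2 (0.2 equiv), CH2Cl2, −20 °C
Reagents that add atoms: 3-chloroperbenzoic acid O=C(OO)c1cccc(Cl)c1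
Why: Boron trifluoride should ionise the allylic C3 benzoate and the peracid deliver oxygen to C1, which ends as the lactone carbonyl next to the shifted C2=C3 bond (oxidative Ferrier-type rearrangement of a glycal ester to a 2,3-unsaturated δ-lactone), while C4 and C5 keep their configuration.

Step 3
Reactants: 4 4-O-benzoyl-6-O-(tert-butyldiphenylsilyl)-2,3-dideoxy-D-erythro-hex-2-enono-1,5-lactone
Product: 5 4-O-benzoyl-6-O-(tert-butyldiphenylsilyl)-D-mannono-1,5-lactone
Conditions: K2OsO4·2H2O (2 mol %), NMO (1.3 equiv), citric acid (1 equiv), t-BuOH/H2O 1:1, rt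
Reagents that add atoms: N-methylmorpholine N-oxide C[N+]1([O-])CCOCC1; water O
Why: Catalytic osmylation (Upjohn dihydroxylation in its citric-acid variant for electron-poor alkenes) should add both hydroxyls cis and from the face anti to the allylic C4 benzoate, as the empirical rule for allylic esters predicts, which sets C2 and C3 in the D-manno sense, and the slightly acidic medium should keep the benzoate on O4 so that the lactone cannot contract to the γ-lactone.

Step 4
Reactants: 5 4-O-benzoyl-6-O-(tert-butyldiphenylsilyl)-D-mannono-1,5-lactone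
Product: 6 4-O-benzoyl-6-O-(tert-butyldiphenylsilyl)-2,3-O-isopropylidene-D-mannono-1,5-lactone
Conditions: 2,2-dimethoxypropane, CSA (cat.), acetone, rt
Reagents that add atoms: 2,2-dimethoxypropane COC(C)(C)OC
Why: Acid-catalysed transacetalisation should close the isopropylidene acetal on the cis-2,3-diol of the lactone (acetonide formation), which protects both hydroxyls until the last step and later holds the C3–O bond near the plane of the lactone enolate.

Step 5
Reactants: 6 4-O-benzoyl-6-O-(tert-butyldiphenylsilyl)-2,3-O-isopropylidene-D-mannono-1,5-lactone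
Product: 7 4-O-benzoyl-2,3-O-isopropylidene-D-mannono-1,5-lactone
Conditions: HF·pyridine, THF/pyridine, 0 °C to rt
Reagents that add atoms: none
Why: Hydrogen fluoride–pyridine should cleave the silyl ether under slightly acidic conditions (fluoride-mediated desilylation) that neither open the lactone nor move the C4 benzoate to O6.

Step 6
Reactants: 7 4-O-benzoyl-2,3-O-isopropylidene-D-mannono-1,5-lactone
Product: 8 4-O-benzoyl-2,3-O-isopropylidene-D-manno-hexodialdono-1,5-lactone (the C6 aldehyde of 7)
Conditions: Dess–Martin periodinane (1.3 equiv), CH2Cl2, 0 °C to rt; crude product used directly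
Reagents that add atoms: none
Why: Dess–Martin oxidation should give the aldehyde without base, which matters because C5–H of the product is acidic and sits β to the benzoate, and the crude aldehyde is used at once.

Step 7
Reactants: 8 4-O-benzoyl-2,3-O-isopropylidene-D-manno-hexodialdono-1,5-lactone
Product: 9 (6E)-4-O-benzoyl-6,7-dideoxy-2,3-O-isopropylidene-7-(4,4,5,5-tetramethyl-1,3,2-dioxaborolan-2-yl)-D-manno-hept-6-enono-1,5-lactone
Conditions: Cl2CHB(pin) (2 equiv), CrCl2 (8 equiv), LiI (4 equiv), THF, rt
Reagents that add atoms: 2-(dichloromethyl)-4,4,5,5-tetramethyl-1,3,2-dioxaborolane ClC(Cl)B1OC(C)(C)C(C)(C)O1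
Why: The geminal dichromium reagent formed from the dihalomethylboronate and chromium(II) should add to the aldehyde and eliminate to the (E)-alkenylboronate (Takai–Utimoto olefination, boron variant) under non-basic conditions that the lactone, the benzoate and the C5 stereocentre tolerate.

Step 8
Reactants: 9 (6E)-alkenylboronate lactone
Product: 10 (6E)-4-O-benzoyl-7-(benzoyloxy)-6,7-dideoxy-2,3-O-isopropylidene-D-manno-hept-6-enono-1,5-lactone (C5 carries an (E)-2-(benzoyloxy)vinyl group)
Conditions: Cu(OAc)2 (2 equiv), PhCO2H (3 equiv), Et3N (4 equiv), 4 Å MS, DMF, 40 °C, dry air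
Reagents that add atoms: benzoic acid O=C(O)c1ccccc1
Why: Copper(II)-mediated oxidative coupling of the alkenylboronate with benzoic acid (Chan–Lam–Evans enol esterification) forms the vinylic C–O bond with retention of alkene geometry, so the E configuration that the key step needs is carried into the enol benzoate.

Step 9
Reactants: 10 (6E)-enol benzoate lactone
Product: 13 (3aR,4S,7R,7aS)-4,7-bis(benzoyloxy)-2,2-dimethyl-4,7-dihydro-1,3-benzodioxole-3a(7aH)-carboxylic acid, via silyl ketene acetal 11 (not isolated), via trimethylsilyl ester 12 (not isolated)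
Conditions: LiHMDS (1.3 equiv), TMSCl/Et3N (1:1, 5 equiv), THF, −78 °C; then toluene, 105 °C; then 1 M HCl, THF, 0 °C
Reagents that add atoms: none
Why: Kinetic deprotonation at C2 with silylation in situ gives ketene acetal 11, a 1,5-diene C2=C1–O5–C5–C6=C7, and heating triggers an Ireland–Claisen [3,3]-sigmatropic shift that forms the C2–C7 bond as the C5–O5 bond breaks, leaving old C1 as the silyl ester that the work-up hydrolyses. The closest known reaction type is the Claisen ring contraction of 6-alkenyl δ-lactone silyl ketene acetals to cyclohex-3-enecarboxylic acids, together with its oxygen analogue, the dioxanone-to-dihydropyran rearrangement. The cyclohexene closes by suprafacial C–C bond formation between the enolate carbon and the alkene terminus through a boat-shaped six-atom array, because the two-carbon tether C3–C4 links the two termini; the lactone ring is lost in the same event and the new ring C=C (old C5=C6) can only be cis. The quaternary centre (old C2) is controlled by C5, since the bond must form on the lactone face that carries the alkenyl group, which puts the carboxyl carbon cis to the C4 benzoate and the acetal oxygen cis to O3; the benzoate-bearing centre (old C7) is controlled by the E geometry of the enol benzoate, whose outward-pointing oxygen ends cis to the carboxyl carbon in the boat. The step needs C2 enolisation without β-elimination or benzoyl transfer and a single transition-state shape; the first is secured by the cis-fused dioxolane, which holds the C3–O bond near the enolate plane, by benzoates that lack α-hydrogens and by trapping the enolate as it forms, and the second because a chair cannot be spanned by the two-atom tether.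

Step 10
Reactants: 13 acetonide acid
Product: 15 (3aR,4S,7R,7aS)-3a-(hydroxymethyl)-2,2-dimethyl-3a,4,7,7a-tetrahydro-1,3-benzodioxole-4,7-diyl dibenzoate, via acyl imidazolide 14 (not isolated)
Conditions: CDI (1.3 equiv), THF, rt; then NaBH4 (3 equiv), H2O, 0 °C; AcOH quench
Reagents that add atoms: none
Why: Activation of the hindered acid as its acyl imidazolide and short borohydride reduction (reduction of an activated carboxylic acid derivative to the primary alcohol) should convert the helper carboxyl group into the hydroxymethyl group faster than the unactivated benzoates react, the quaternary centre being untouched.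

Step 11
Reactants: 15 acetonide alcohol
Product: 16 (1R,4S,5S,6S)-5,6-dihydroxy-5-(hydroxymethyl)cyclohex-2-ene-1,4-diyl dibenzoate (CNP0212417.1)
Conditions: TFA/H2O 9:1, 0 °C to rt
Reagents that add atoms: none
Why: Aqueous trifluoroacetic acid should hydrolyse the isopropylidene acetal to the cis-diol (acid-catalysed acetal hydrolysis) under conditions in which the two benzoates neither cleave nor migrate.

**Compound list**

1 | D-glucal | OC[C@H]1OC=C[C@@H](O)[C@@H]1O | starting material
2 | 6-O-(tert-butyldiphenylsilyl)-D-glucal | CC(C)(C)[Si](OC[C@H]1OC=C[C@@H](O)[C@@H]1O)(c1ccccc1)c1ccccc1 | intermediate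
3 | 3,4-di-O-benzoyl-6-O-(tert-butyldiphenylsilyl)-D-glucal | CC(C)(C)[Si](OC[C@H]1OC=C[C@@H](OC(=O)c2ccccc2)[C@@H]1OC(=O)c1ccccc1)(c1ccccc1)c1ccccc1 | intermediate
4 | 4-O-benzoyl-6-O-(tert-butyldiphenylsilyl)-2,3-dideoxy-D-erythro-hex-2-enono-1,5-lactone | CC(C)(C)[Si](OC[C@H]1OC(=O)C=C[C@@H]1OC(=O)c1ccccc1)(c1ccccc1)c1ccccc1 | intermediate
5 | 4-O-benzoyl-6-O-(tert-butyldiphenylsilyl)-D-mannono-1,5-lactone | CC(C)(C)[Si](OC[C@H]1OC(=O)[C@@H](O)[C@@H](O)[C@@H]1OC(=O)c1ccccc1)(c1ccccc1)c1ccccc1 | intermediate
6 | 4-O-benzoyl-6-O-(tert-butyldiphenylsilyl)-2,3-O-isopropylidene-D-mannono-1,5-lactone | CC(C)(C)[Si](OC[C@H]1OC(=O)[C@H]2OC(C)(C)O[C@H]2[C@@H]1OC(=O)c1ccccc1)(c1ccccc1)c1ccccc1 | intermediate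
7 | 4-O-benzoyl-2,3-O-isopropylidene-D-mannono-1,5-lactone | OC[C@H]1OC(=O)[C@H]2OC(C)(C)O[C@H]2[C@@H]1OC(=O)c1ccccc1 | intermediate
8 | 4-O-benzoyl-2,3-O-isopropylidene-D-manno-hexodialdono-1,5-lactone (C6 aldehyde) | O=C[C@H]1OC(=O)[C@H]2OC(C)(C)O[C@H]2[C@@H]1OC(=O)c1ccccc1 | intermediate
9 | (6E)-4-O-benzoyl-6,7-dideoxy-2,3-O-isopropylidene-7-(pinacolatoboryl)-D-manno-hept-6-enono-1,5-lactone | CC1(C)OB(/C=C/[C@H]2OC(=O)[C@H]3OC(C)(C)O[C@H]3[C@@H]2OC(=O)c2ccccc2)OC1(C)C | intermediate
10 | (6E)-4-O-benzoyl-7-(benzoyloxy)-6,7-dideoxy-2,3-O-isopropylidene-D-manno-hept-6-enono-1,5-lactone | O=C(O/C=C/[C@H]1OC(=O)[C@H]2OC(C)(C)O[C@H]2[C@@H]1OC(=O)c1ccccc1)c1ccccc1 | intermediate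
11 | 1-O-trimethylsilyl ketene acetal of 10 (C1=C2 enol silyl ether of the lactone) | O=C(O/C=C/[C@H]1OC(O[Si](C)(C)C)=C2OC(C)(C)O[C@H]2[C@@H]1OC(=O)c1ccccc1)c1ccccc1 | intermediate
12 | trimethylsilyl (3aR,4S,7R,7aS)-4,7-bis(benzoyloxy)-2,2-dimethyl-4,7-dihydro-1,3-benzodioxole-3a(7aH)-carboxylate | O=C(O[C@H]1C=C[C@@H](OC(=O)c2ccccc2)[C@@H]2OC(C)(C)O[C@]12C(=O)O[Si](C)(C)C)c1ccccc1 | intermediate
13 | (3aR,4S,7R,7aS)-4,7-bis(benzoyloxy)-2,2-dimethyl-4,7-dihydro-1,3-benzodioxole-3a(7aH)-carboxylic acid | O=C(O[C@H]1C=C[C@@H](OC(=O)c2ccccc2)[C@@H]2OC(C)(C)O[C@]12C(=O)O)c1ccccc1 | intermediate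
14 | 1-acylimidazole (imidazolide) of acid 13 | O=C(O[C@H]1C=C[C@@H](OC(=O)c2ccccc2)[C@@H]2OC(C)(C)O[C@]12C(=O)n1ccnc1)c1ccccc1 | intermediate
15 | (3aR,4S,7R,7aS)-3a-(hydroxymethyl)-2,2-dimethyl-3a,4,7,7a-tetrahydro-1,3-benzodioxole-4,7-diyl dibenzoate | O=C(O[C@H]1C=C[C@@H](OC(=O)c2ccccc2)[C@@H]2OC(C)(C)O[C@]12CO)c1ccccc1 | intermediate
16 | (1R,4S,5S,6S)-5,6-dihydroxy-5-(hydroxymethyl)cyclohex-2-ene-1,4-diyl dibenzoate (CNP0212417.1) | O=C(O[C@H]1C=C[C@@H](OC(=O)c2ccccc2)[C@H](O)[C@@]1(O)CO)c1ccccc1 | target

**Step count and risks**

Total step count: 11. Longest linear sequence: 11 steps from D-glucal; the route is fully linear.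

Steps most likely to fail:

1. Step 9 (key step). What may go wrong: benzoyl transfer from the enol benzoate or the C4 benzoate to the amide base or to the lactone enolate, β-elimination of the C3 oxygen before silylation, or decay of the ketene acetal because the boat-type rearrangement is slow. The fallback sets out from boronate 9 and comes back at acid 13; it forms the C–C bond first and introduces the oxygen afterwards. Boronate 9, which has no acyl group on the alkene terminus, is enolised and silylated by the same protocol to ketene acetal F1. Heating rearranges it to trimethylsilyl ester F2, and acidic work-up gives allylic boronate acid F3, with boron in the position the benzoate oxygen would occupy. Oxidation of the C–B bond with retention (NaBO3·4H2O, THF/H2O) gives hydroxy acid F4. Benzoyl chloride in pyridine then benzoylates the alcohol and the carboxyl group (mixed anhydride F5), and aqueous NaHCO3 hydrolyses the anhydride to acid 13.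

2. Step 8. What may go wrong: slow transfer of the alkenyl group from the pinacol boronate to copper, protodeboronation or homocoupling of the alkenyl group, or base-induced opening of the lactone during a long reaction. The fallback sets out from aldehyde 8 and comes back at enol benzoate 10; it uses a vinyl halide in place of the boron compound. Takai iodo-olefination (CHI3, CrCl2, THF, 0 °C) gives (E)-vinyl iodide F6. A copper(I)-catalysed Ullmann-type vinylation of benzoic acid (CuI, a phenanthroline ligand, Cs2CO3, toluene, 80 °C) then forms the enol ester with retention of geometry.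

3. Step 7. What may go wrong: loss of benzoate by β-elimination from aldehyde 8, epimerisation at C5 during a slow olefination with the bulky boryl-chromium reagent, or erosion of E selectivity. The fallback sets out from aldehyde 8 and comes back at boronate 9; it separates the C–C bond formation from the introduction of boron. Non-basic methylenation with Zn/CH2Br2/TiCl4 (Takai–Lombardo) gives vinyl lactone F7. Cross-metathesis of F7 with vinylboronic acid pinacol ester (second-generation Hoveyda–Grubbs catalyst, CH2Cl2, 40 °C) should then give the (E)-alkenylboronate.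

**Further compounds**

F1 | step 9 | 1-O-trimethylsilyl ketene acetal of boronate 9 | CC1(C)OB(/C=C/[C@H]2OC(O[Si](C)(C)C)=C3OC(C)(C)O[C@H]3[C@@H]2OC(=O)c2ccccc2)OC1(C)C
F2 | step 9 | trimethylsilyl ester of the ring-contracted allylic boronate acid | CC1(C)OB([C@H]2C=C[C@@H](OC(=O)c3ccccc3)[C@@H]3OC(C)(C)O[C@]23C(=O)O[Si](C)(C)C)OC1(C)C
F3 | step 9 | allylic boronate acid (acid 13 with pinacolatoboryl in place of the C4 benzoyloxy group, same configuration) | CC1(C)OB([C@H]2C=C[C@@H](OC(=O)c3ccccc3)[C@@H]3OC(C)(C)O[C@]23C(=O)O)OC1(C)C
F4 | step 9 | hydroxy acid (acid 13 with free hydroxyl at C4 of the benzodioxole) | O[C@H]1C=C[C@@H](OC(=O)c2ccccc2)[C@@H]2OC(C)(C)O[C@]12C(=O)O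
F5 | step 9 | mixed benzoic anhydride of acid 13 | O=C(O[C@H]1C=C[C@@H](OC(=O)c2ccccc2)[C@@H]2OC(C)(C)O[C@]12C(=O)OC(=O)c1ccccc1)c1ccccc1
F6 | step 8 | (6E)-4-O-benzoyl-6,7-dideoxy-7-iodo-2,3-O-isopropylidene-D-manno-hept-6-enono-1,5-lactone | I/C=C/[C@H]1OC(=O)[C@H]2OC(C)(C)O[C@H]2[C@@H]1OC(=O)c1ccccc1
F7 | step 7 | 4-O-benzoyl-6,7-dideoxy-2,3-O-isopropylidene-D-manno-hept-6-enono-1,5-lactone (5-vinyl lactone) | C=C[C@H]1OC(=O)[C@H]2OC(C)(C)O[C@H]2[C@@H]1OC(=O)c1ccccc1
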